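Its constants are those of an exercise; the flask was simulated.

**The leftover.** Of the 0.300 M of reagent charged, 5.0% of the starting material, counted wholly as product, leaves 0.295 M, so we take the reagent concentration [B] as charged.

starting material 0.10 M; reagent 3.00 equiv; protic impurity 0.0200 M; free catalyst 0.5 mol%

    starting material + free catalyst → free catalyst + open intermediate (k1 = 0.46 /M/s)
    free catalyst + open intermediate ⇌ catalyst intermediate (K2 = 17 /M, k2 = 0.45 /M/s)
    reagent + catalyst intermediate → free catalyst + product (k3 = 0.076 /M/s)
    starting material + protic impurity → quenched substrate (k4 = 0.0051 /M/s)

* the form that holds most of the catalyst when 5.0% of the starting material are converted (free catalyst / catalyst intermediate)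
* its share of the catalyst then
* apparent order in reagent when 5.0% of the starting material are converted (percent change of the rate of making product for one percent more reagent charged)
* apparent order in free catalyst when 5.0% of the starting material are converted (percent change of the rate of making product for one percent more free catalyst charged)

**Two exits.** Catalyst intermediate leaves either backwards, at 0.0265 /s (capture constant over equilibrium constant), or forwards with reagent, at 0.0228 /s. The two exits are equal at the crossover concentration B*, the back constant over the constant of the reagent step, 0.348 M. If catalyst intermediate is made as fast as it leaves, the rate goes as [B]/(B*+[B]), and the order in reagent is B*/(B*+[B]) = 0.537.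

**First doubt.** That assumes the catalyst stays free, so we need the open intermediate. From 5.00 × 10⁻⁴ M of free catalyst, starting material goes to open intermediate and to quenched substrate in the ratio 2.25. A share f = 0.693 of the converted part is therefore open intermediate, 0.00346 M. Catalyst intermediate over free catalyst is then 0.0316, which leaves nearly all the catalyst free, 96.9%. Free catalyst is the resting state.

**Second doubt.** The flask is young. By our reckoning, reaching 5.0% takes t = 154 s, while catalyst intermediate adjusts in τ = 20.3 s. That is shorter, but it is still 0.132 of t. Open intermediate rises nearly evenly, so catalyst intermediate trails it by τ. The ratio falls to 0.0275 and the free share rises to 97.3%. Faster exits also shorten the trail, which gives some order back: reagent's order becomes 0.607. More free catalyst acts directly and also diverts part of the starting material from quenching, while reaching 5.0% sooner counts against it. Its order comes to 1.20.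

**The forecast.** The forecast named free catalyst at 97.3%, with orders 0.6 in reagent and 1.2 in free catalyst, holding that “reversal and product formation compete about equally”.

**The flask.** The flask gives free catalyst at 97.3%, with orders 0.61 in reagent and 1.2 in free catalyst. At 0.692 h, catalyst intermediate is made 1.01 times as fast as it is used up, each step taken net, so the plain balance is close there. Now B* once more, at 3.00 h: reagent at 90% of its charge is 0.271 M, and open intermediate at 42.3% of the starting material charged is 0.0423 M. B*/(B*+[B]) is then 0.562, which puts 28.8% of the catalyst in catalyst intermediate, and the flask holds 28.8%.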